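**Plan**

1. Numbering: the carbocycle is a cycloheptane, C1 (lactone O–CH), C2 (ring-fusion CH), C3 (CH2), C4 (CHOH), C5 (CHMe), C6 (C(OH)–crotonoyl), C7 (CH–O-isovalerate); C8, C9, C10 are the lactone α-carbon, carbonyl and exocyclic CH2; β is the face of the C4 hydroxyl, and "cyclohept-7-ene" means the C7=C1 alkene.
2. Cuts: the C7 ester; the lactone O–C1 bond (back to a C7/C1 epoxide and a C9 acid made from an isopropenyl methyl); the crotonoyl Cα=Cβ bond and the C6–acyl bond (back to a C6 ketone); C4–OH back to a ketone; then the ring bond C2–C3.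
3. Enabling feature: in the seven-membered carbocycle the C3 methylene lies between the C4 oxygen and the C2 stereocentre, and C7/C1 carry vicinal oxygens where an alkene can stand. This is a cyclohept-4-enone (C4=O, C7=C1), the [3,3] product of a 2-methylene-5-alkenyltetrahydrofuran (ring O, C4, C5, C6, C7).
4. Forward order: crotylboration builds the C4–C7 chain; a γ-butyrolactone (temporary five-membered ring) is closed, olefinated and methylenated; the Claisen shift turns the furan into the cycloheptenone; C4 and C6 exchange oxidation levels and C6 gains the crotonoyl group; the α-methylene lactone ring closes last, then esterification and desilylation.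
5. Stereochemistry: the C7 carbinol of the furan comes from (R)-glyceraldehyde acetonide and is traded for C2 in the chair Claisen transition state; C5 and C6 come from the anti-selective (E)-crotylboration; C4 from hydride delivery by the C6 hydroxyl; the C6 quaternary centre from addition anti to the C5 methyl; the final C7 and C1 from β-face epoxidation and invertive lactonisation by the α-face acid.

Key step: step 8

Remark: minor diastereomers from steps 1, 10, 13 and 19 are assumed to be removable by chromatography, and the γ-lactone (not the δ-lactone) is assumed to be the closure product of step 4.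

**Route**

Step 1
Reactants: 1 (R)-2,3-O-isopropylideneglyceraldehyde; 2 (E)-crotylboronic acid pinacol ester
Product: 4 (1S,2S)-1-[(4R)-2,2-dimethyl-1,3-dioxolan-4-yl]-2-methylbut-3-en-1-ol (anti,anti homoallylic alcohol), via borate ester 3 (not isolated)
Conditions: CH2Cl2 (2 M), rt, 48 h; aq. NaHCO3 work-up
Reagents that add atoms: none
Why: Allylboration through a closed chair (Zimmerman–Traxler) transition state should turn the E geometry of the crotyl unit into the anti C5-methyl/C6-hydroxyl pair, and attack anti to the α-oxygen of the aldehyde (Felkin–Anh control) should place the C6 hydroxyl anti to the C7 oxygen from (R)-glyceraldehyde, so the anti,anti isomer is expected as the main product after hydrolysis of borate 3.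

Step 2
Reactants: 4 (1S,2S)-1-[(4R)-2,2-dimethyl-1,3-dioxolan-4-yl]-2-methylbut-3-en-1-ol
Product: 5 tert-butyldimethylsilyl ether of 4
Conditions: TBSOTf, 2,6-lutidine, CH2Cl2, −78 to 0 °C
Reagents that add atoms: tert-butyldimethylsilyl triflate, CC(C)(C)[Si](C)(C)OS(=O)(=O)C(F)(F)F
Why: Silylation with the silyl triflate and a hindered pyridine base is the standard way to cap a flanked secondary alcohol and touches neither the acetonide nor a stereocentre.

Step 3
Reactants: 5 tert-butyldimethylsilyl ether of 4
Product: 6 (2R,3S)-3-(tert-butyldimethylsilyloxy)-3-[(4R)-2,2-dimethyl-1,3-dioxolan-4-yl]-2-methylpropanoic acid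
Conditions: RuCl3·xH2O (3 mol%), NaIO4 (4.2 equiv), MeCN/EtOAc/H2O (2:2:3), rt
Reagents that add atoms: sodium periodate, [Na+].[O-]I(=O)(=O)=O (oxygen passed on through RuO4); water, O
Why: RuO4 generated catalytically from RuCl3 and NaIO4 cleaves the terminal vinyl group oxidatively to the C4 carboxylic acid under weakly acidic conditions that should leave the silyl ether, the acetonide and the α-stereocentre C5 unchanged.

Step 4
Reactants: 6 (2R,3S)-3-(tert-butyldimethylsilyloxy)-3-[(4R)-2,2-dimethyl-1,3-dioxolan-4-yl]-2-methylpropanoic acid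
Product: 8 (3R,4S,5R)-4-(tert-butyldimethylsilyloxy)-5-(hydroxymethyl)-3-methyldihydrofuran-2(3H)-one, via dihydroxy acid 7 (not isolated)
Conditions: AcOH/H2O (4:1), 40 °C; then PhMe, azeotropic removal of water
Reagents that add atoms: none
Why: Aqueous acetic acid hydrolyses the terminal acetonide faster than the hindered secondary silyl ether, and the freed C7 hydroxyl should then close the five-membered lactone onto the C4 acid (acid-catalysed lactonisation, γ favoured over δ) without change at any stereocentre.

Step 5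
Reactants: 8 (3R,4S,5R)-4-(tert-butyldimethylsilyloxy)-5-(hydroxymethyl)-3-methyldihydrofuran-2(3H)-one
Product: 9 (2S,3S,4R)-3-(tert-butyldimethylsilyloxy)-4-methyl-5-oxotetrahydrofuran-2-carbaldehyde
Conditions: Dess–Martin periodinane, NaHCO3, CH2Cl2, 0 °C to rt; used crude
Reagents that add atoms: none
Why: Dess–Martin oxidation works near neutrality, so the α-acyloxy aldehyde should form without epimerisation at C7 or β-elimination of the C6 silyloxy group.

Step 6
Reactants: 9 (2S,3S,4R)-3-(tert-butyldimethylsilyloxy)-4-methyl-5-oxotetrahydrofuran-2-carbaldehyde; 10 1-(triphenylphosphoranylidene)propan-2-one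
Product: 11 (3R,4S,5R)-4-(tert-butyldimethylsilyloxy)-3-methyl-5-[(E)-3-oxobut-1-en-1-yl]dihydrofuran-2(3H)-one
Conditions: CH2Cl2, rt
Reagents that add atoms: none
Why: Wittig olefination with the stabilised acetonyl ylide needs no added base and, through reversible oxaphosphetane formation, should give the E-configured C1=C2 enone with C7 untouched.

Step 7
Reactants: 11 (3R,4S,5R)-4-(tert-butyldimethylsilyloxy)-3-methyl-5-[(E)-3-oxobut-1-en-1-yl]dihydrofuran-2(3H)-one
Product: 13 (2R,3S,4R)-3-(tert-butyldimethylsilyloxy)-4-methyl-5-methylidene-2-[(E)-3-methylbuta-1,3-dien-1-yl]tetrahydrofuran, via dienyl lactone 12 (not isolated)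
Conditions: Cp2TiMe2 (4 equiv), PhMe, 70 °C, dark; filtration through basic Al2O3 (1% Et3N in eluent)
Reagents that add atoms: dimethyltitanocene Cp2TiMe2, [CH3-].[CH3-].[Ti+4].c1cc[cH-]c1.c1cc[cH-]c1
Why: Petasis methylenation with Cp2Ti=CH2, released thermally from Cp2TiMe2 and non-basic, should convert first the ketone into the isopropenyl diene 12 and then the lactone carbonyl C4 into the exocyclic enol ether (C3), assembling the allyl vinyl ether without risk to the C5 and C7 stereocentres.

Step 8
Reactants: 13 (2R,3S,4R)-3-(tert-butyldimethylsilyloxy)-4-methyl-5-methylidene-2-[(E)-3-methylbuta-1,3-dien-1-yl]tetrahydrofuran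
Product: 14 (2R,3R,6R)-3-(tert-butyldimethylsilyloxy)-2-methyl-6-(prop-1-en-2-yl)cyclohept-4-en-1-one (route numbering: C4 ketone with 5α-Me, 6α-OTBS and 2α-isopropenyl all cis, C7=C1 alkene)
Conditions: PhMe (0.02 M), 2,6-di-tert-butyl-4-methylpyridine (0.1 equiv), NaOH-washed sealed tube, 185 °C
Reagents that add atoms: none
Why: Heating triggers a concerted suprafacial [3,3]-sigmatropic shift of the allyl vinyl ether C3=C4–O–C7–C1=C2, in which C2–C3 forms while O–C7 breaks, and the gain of the C4 carbonyl drives it forward. The closest known reaction type is the thermal Claisen ring expansion of 2-methylene-5-vinyltetrahydrofurans to cyclohept-4-enones. The seven-membered carbocycle (C4–C5–C6–C7–C1–C2–C3) closes by sigmatropic union of the termini C2 and C3 across the furan, a two-carbon enlargement of the five-membered ether through a chair-like array shaped like an 8-oxabicyclo[3.2.1]octane, in which the C5–C6 bridge sits axial on C7 and therefore gives the cis C7=C1 alkene. The new stereocentre C2 is controlled by chirality transfer from C7: the E-dienyl terminus takes the equatorial site of the chair, which puts the isopropenyl group on the face of the exo C5 methyl and C6 silyloxy groups. The step needs the chair to win over the boat and the rearrangement to outrun acid-catalysed exo-to-endo isomerisation of the enol ether and dimerisation of the diene; the trans placing of the dienyl group relative to both furan substituents keeps the forming three-carbon bridge unhindered, and base-washed glass, a hindered pyridine and high dilution guard against the side reactions.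

Step 9
Reactants: 14 (2R,3R,6R)-3-(tert-butyldimethylsilyloxy)-2-methyl-6-(prop-1-en-2-yl)cyclohept-4-en-1-one
Product: 15 6α-hydroxy-5α-methyl-2α-isopropenylcyclohept-7-en-4-one
Conditions: HF·pyridine, pyridine, THF, 0 °C to rt
Reagents that add atoms: none
Why: Fluoride-mediated desilylation with buffered HF·pyridine frees the C6 hydroxyl under mildly acidic conditions, which should avoid the E1cB dehydration and retro-aldol cleavage that basic fluoride sources could cause in this β-hydroxy ketone.

Step 10
Reactants: 15 6α-hydroxy-5α-methyl-2α-isopropenylcyclohept-7-en-4-one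
Product: 16 5α-methyl-2α-isopropenylcyclohept-7-ene-4β,6α-diol
Conditions: Me4NBH(OAc)3 (5 equiv), MeCN/AcOH (1:1), −30 °C; aq. KNaC4H4O6 work-up
Reagents that add atoms: none
Why: In this Evans–Saksena reduction the C6 hydroxyl exchanges onto boron and delivers hydride within the molecule to the α face of the C4 ketone, so the new C4 hydroxyl should come out β, 1,3-anti to the C6 hydroxyl and trans to the C5 methyl.

Step 11
Reactants: 16 5α-methyl-2α-isopropenylcyclohept-7-ene-4β,6α-diol
Product: 17 4β-hydroxy-5α-methyl-2α-isopropenylcyclohept-7-en-6-one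
Conditions: MnO2 (excess), CH2Cl2, rt
Reagents that add atoms: none
Why: MnO2 oxidises allylic alcohols selectively, so only the C6 carbinol next to the C7=C1 alkene is taken to the enone while the saturated C4 alcohol and the epimerisable C5 centre are left alone.

Step 12
Reactants: 17 4β-hydroxy-5α-methyl-2α-isopropenylcyclohept-7-en-6-one
Product: 18 4β-(tert-butyldimethylsilyloxy)-5α-methyl-2α-isopropenylcyclohept-7-en-6-one
Conditions: TBSOTf, 2,6-lutidine, CH2Cl2, −78 °C
Reagents that add atoms: tert-butyldimethylsilyl triflate, CC(C)(C)[Si](C)(C)OS(=O)(=O)C(F)(F)F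
Why: Low-temperature silylation with the triflate and 2,6-lutidine protects the C4 hydroxyl before the organolithium step and is mild enough not to cause β-elimination from the β-hydroxy ketone.

Step 13
Reactants: 18 4β-(tert-butyldimethylsilyloxy)-5α-methyl-2α-isopropenylcyclohept-7-en-6-one
Product: 20 6β-acetyl-4β-(tert-butyldimethylsilyloxy)-5α-methyl-2α-isopropenylcyclohept-7-en-6α-ol, via enol ether adduct 19 (not isolated)
Conditions: ethyl vinyl ether, t-BuLi, THF, −78 to 0 °C; then 18, −78 °C; then 0.5 M aq. HCl, THF, 0 °C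
Reagents that add atoms: ethyl vinyl ether, C=COCC (lithiated in the flask with t-BuLi); water, O
Why: 1,2-Addition of the acyl-anion equivalent 1-ethoxyvinyllithium to the C6 carbonyl should take place on the β face, anti to the flanking C5 methyl (equatorial-type attack on the conformer with trans-diequatorial C4-OTBS and C5-Me), which sets C6 with the carbon substituent β and the hydroxyl α, and dilute acid then hydrolyses the enol ether of 19 to the methyl ketone.

Step 14
Reactants: 20 6β-acetyl-4β-(tert-butyldimethylsilyloxy)-5α-methyl-2α-isopropenylcyclohept-7-en-6α-ol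
Product: 21 6α-O-triethylsilyl ether of 20
Conditions: TESOTf, 2,6-lutidine, CH2Cl2, −78 to 0 °C
Reagents that add atoms: triethylsilyl triflate, CC[Si](CC)(CC)OS(=O)(=O)C(F)(F)F
Why: Silylation of the tertiary hydroxyl with the triflate means the following enolate chemistry needs only one equivalent of base and, later, that this group no longer directs a peracid to the α face but shields it.

Step 15
Reactants: 21 6α-O-triethylsilyl ether of 20
Product: 22 6β-(3-hydroxybutanoyl)-4β-(tert-butyldimethylsilyloxy)-6α-(triethylsilyloxy)-5α-methyl-2α-isopropenylcyclohept-7-ene (both carbinol epimers)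
Conditions: LiN(i-Pr)2 (1.2 equiv), THF, −78 °C; CH3CHO; AcOH quench at −78 °C
Reagents that add atoms: acetaldehyde, CC=O
Why: In this directed aldol addition the lithium enolate can form only on the methyl side because C6 is quaternary, and the new carbinol centre is of no consequence because it is removed in the next step.

Step 16
Reactants: 22 6β-(3-hydroxybutanoyl)-4β-(tert-butyldimethylsilyloxy)-6α-(triethylsilyloxy)-5α-methyl-2α-isopropenylcyclohept-7-ene
Product: 24 6β-[(E)-but-2-enoyl]-4β-(tert-butyldimethylsilyloxy)-6α-(triethylsilyloxy)-5α-methyl-2α-isopropenylcyclohept-7-ene, via mesylate 23 (not isolated)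
Conditions: MsCl, Et3N, CH2Cl2, 0 °C; then DBU, rt
Reagents that add atoms: none
Why: Mesylation followed by base-induced E1cB elimination of the β-mesyloxy ketone 23 should give the conjugated enone with the thermodynamically favoured E geometry.

Step 17
Reactants: 24 6β-[(E)-but-2-enoyl]-4β-(tert-butyldimethylsilyloxy)-6α-(triethylsilyloxy)-5α-methyl-2α-isopropenylcyclohept-7-ene
Product: 26 enal with the 2α-(3-oxoprop-1-en-2-yl) side chain (C9 aldehyde; all else as in 24), via allylic alcohol 25 (not isolated)
Conditions: SeO2 (0.5 equiv), t-BuOOH (3 equiv), CH2Cl2, rt; then MnO2, CH2Cl2, rt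
Reagents that add atoms: tert-butyl hydroperoxide, CC(C)(C)OO (oxygen passed on through SeO2, O=[Se]=O)
Why: SeO2 allylic oxidation (ene reaction then [2,3]-sigmatropic shift) should select the electron-richer 1,1-disubstituted isopropenyl alkene over the enone and oxidise its methyl group rather than the hindered tertiary C2–H, and MnO2 then converges the allylic alcohol 25 and any enal formed directly.

Step 18
Reactants: 26 enal with the 2α-(3-oxoprop-1-en-2-yl) side chain
Product: 27 2-substituted acrylic acid (C9 carboxylic acid on the 2α side chain; all else as in 24)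
Conditions: NaClO2, NaH2PO4, 2-methyl-2-butene, t-BuOH/H2O, rt
Reagents that add atoms: sodium chlorite, [Na+].[O-]Cl=O
Why: Pinnick oxidation converts the α-substituted acrolein into the acrylic acid under buffered conditions, with 2-methyl-2-butene trapping HOCl before it can add to the C7=C1 alkene.

Step 19
Reactants: 27 2-substituted acrylic acid
Product: 29 cis-fused α-methylene-γ-lactone (O on C1α and C8 on C2α) with 7β-OH, 6α-OTES, 6β-crotonoyl, 5α-Me and 4β-OTBS, via epoxy acid 28 (not isolated)
Conditions: mCPBA, CH2Cl2, 0 °C to rt; then CSA (10 mol%), rt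
Reagents that add atoms: meta-chloroperbenzoic acid, OOC(=O)c1cccc(Cl)c1
Why: Prilezhaev epoxidation should single out the only electron-rich alkene (C7=C1) and approach its β face, away from the α-disposed C6 triethylsilyloxy group and C2 side chain, after which the α-face carboxylic acid opens the epoxide at C1 with inversion (acid-catalysed 5-exo SN2 closure) to give the cis-fused γ-lactone with the C7 hydroxyl β, an α-epoxide being unable to lactonise and therefore separable.

Step 20
Reactants: 29 cis-fused α-methylene-γ-lactone with 7β-OH; 30 isovaleryl chloride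
Product: 31 7β-isovalerate of 29
Conditions: pyridine, DMAP (0.3 equiv), CH2Cl2, 0 °C to rt
Reagents that add atoms: none
Why: DMAP-catalysed acylation (nucleophilic catalysis) of the only free hydroxyl, at C7, installs the isovalerate with retention since no bond to C7 is broken.

Step 21
Reactants: 31 7β-isovalerate of 29
Product: 32 CNP0186412.1 (4β,6α-dihydroxy-6β-[(E)-but-2-enoyl]-7β-(3-methylbutanoyloxy)-5α-methylcycloheptane cis-fused at C1–C2 to the α-methylene-γ-butyrolactone)
Conditions: HF (48% aq.), MeCN, 0 °C to rt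
Reagents that add atoms: none
Why: Aqueous HF in acetonitrile cleaves both silyl ethers by fluoride attack at silicon under acidic, non-nucleophilic conditions that the ester, the enone, the tertiary α-ketol and the α-methylene lactone should tolerate.

**Compound list**

1 | (R)-2,3-O-isopropylideneglyceraldehyde | O=C[C@H]1COC(C)(C)O1 | starting material
2 | (E)-crotylboronic acid pinacol ester | C/C=C/CB1OC(C)(C)C(C)(C)O1 | starting material
3 | pinacol borate ester of 4 | C=C[C@H](C)[C@H](OB2OC(C)(C)C(C)(C)O2)[C@H]1COC(C)(C)O1 | intermediate (not isolated)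
4 | (1S,2S)-1-[(4R)-2,2-dimethyl-1,3-dioxolan-4-yl]-2-methylbut-3-en-1-ol | C=C[C@H](C)[C@H](O)[C@H]1COC(C)(C)O1 | intermediate
5 | tert-butyldimethylsilyl ether of 4 | C=C[C@H](C)[C@H](O[Si](C)(C)C(C)(C)C)[C@H]1COC(C)(C)O1 | intermediate
6 | (2R,3S)-3-(tert-butyldimethylsilyloxy)-3-[(4R)-2,2-dimethyl-1,3-dioxolan-4-yl]-2-methylpropanoic acid | OC(=O)[C@H](C)[C@H](O[Si](C)(C)C(C)(C)C)[C@H]1COC(C)(C)O1 | intermediate
7 | (2R,3S,4R)-3-(tert-butyldimethylsilyloxy)-4,5-dihydroxy-2-methylpentanoic acid | OC(=O)[C@H](C)[C@H](O[Si](C)(C)C(C)(C)C)[C@H](O)CO | intermediate (not isolated)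
8 | (3R,4S,5R)-4-(tert-butyldimethylsilyloxy)-5-(hydroxymethyl)-3-methyldihydrofuran-2(3H)-one | O=C1O[C@H](CO)[C@@H](O[Si](C)(C)C(C)(C)C)[C@H]1C | intermediate
9 | (2S,3S,4R)-3-(tert-butyldimethylsilyloxy)-4-methyl-5-oxotetrahydrofuran-2-carbaldehyde | O=C1O[C@H](C=O)[C@@H](O[Si](C)(C)C(C)(C)C)[C@H]1C | intermediate
10 | 1-(triphenylphosphoranylidene)propan-2-one | CC(=O)C=P(c1ccccc1)(c1ccccc1)c1ccccc1 | starting material
11 | (3R,4S,5R)-4-(tert-butyldimethylsilyloxy)-3-methyl-5-[(E)-3-oxobut-1-en-1-yl]dihydrofuran-2(3H)-one | O=C1O[C@H](/C=C/C(C)=O)[C@@H](O[Si](C)(C)C(C)(C)C)[C@H]1C | intermediate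
12 | (3R,4S,5R)-4-(tert-butyldimethylsilyloxy)-3-methyl-5-[(E)-3-methylbuta-1,3-dien-1-yl]dihydrofuran-2(3H)-one | O=C1O[C@H](/C=C/C(C)=C)[C@@H](O[Si](C)(C)C(C)(C)C)[C@H]1C | intermediate (not isolated)
13 | (2R,3S,4R)-3-(tert-butyldimethylsilyloxy)-4-methyl-5-methylidene-2-[(E)-3-methylbuta-1,3-dien-1-yl]tetrahydrofuran | C=C1O[C@H](/C=C/C(C)=C)[C@@H](O[Si](C)(C)C(C)(C)C)[C@H]1C | intermediate (Claisen precursor)
14 | (2R,3R,6R)-3-(tert-butyldimethylsilyloxy)-2-methyl-6-(prop-1-en-2-yl)cyclohept-4-en-1-one | O=C1C[C@@H](C(C)=C)C=C[C@@H](O[Si](C)(C)C(C)(C)C)[C@H]1C | intermediate (Claisen product)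
15 | 6α-hydroxy-5α-methyl-2α-isopropenylcyclohept-7-en-4-one | O=C1C[C@@H](C(C)=C)C=C[C@@H](O)[C@H]1C | intermediate
16 | 5α-methyl-2α-isopropenylcyclohept-7-ene-4β,6α-diol | O[C@@H]1C[C@@H](C(C)=C)C=C[C@@H](O)[C@H]1C | intermediate
17 | 4β-hydroxy-5α-methyl-2α-isopropenylcyclohept-7-en-6-one | O[C@@H]1C[C@@H](C(C)=C)C=CC(=O)[C@H]1C | intermediate
18 | 4β-(tert-butyldimethylsilyloxy)-5α-methyl-2α-isopropenylcyclohept-7-en-6-one | CC(C)(C)[Si](C)(C)O[C@@H]1C[C@@H](C(C)=C)C=CC(=O)[C@H]1C | intermediate
19 | 4β-(tert-butyldimethylsilyloxy)-6β-(1-ethoxyvinyl)-5α-methyl-2α-isopropenylcyclohept-7-en-6α-ol | CC(C)(C)[Si](C)(C)O[C@@H]1C[C@@H](C(C)=C)C=C[C@](O)(C(=C)OCC)[C@H]1C | intermediate (not isolated)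
20 | 6β-acetyl-4β-(tert-butyldimethylsilyloxy)-5α-methyl-2α-isopropenylcyclohept-7-en-6α-ol | CC(C)(C)[Si](C)(C)O[C@@H]1C[C@@H](C(C)=C)C=C[C@](O)(C(C)=O)[C@H]1C | intermediate
21 | 6β-acetyl-4β-(tert-butyldimethylsilyloxy)-6α-(triethylsilyloxy)-5α-methyl-2α-isopropenylcyclohept-7-ene | CC(C)(C)[Si](C)(C)O[C@@H]1C[C@@H](C(C)=C)C=C[C@](O[Si](CC)(CC)CC)(C(C)=O)[C@H]1C | intermediate
22 | 6β-(3-hydroxybutanoyl) analogue of 21 (carbinol epimers) | CC(C)(C)[Si](C)(C)O[C@@H]1C[C@@H](C(C)=C)C=C[C@](O[Si](CC)(CC)CC)(C(=O)CC(C)O)[C@H]1C | intermediate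
23 | 6β-(3-methanesulfonyloxybutanoyl) analogue of 21 | CC(C)(C)[Si](C)(C)O[C@@H]1C[C@@H](C(C)=C)C=C[C@](O[Si](CC)(CC)CC)(C(=O)CC(C)OS(C)(=O)=O)[C@H]1C | intermediate (not isolated)
24 | 6β-[(E)-but-2-enoyl]-4β-(tert-butyldimethylsilyloxy)-6α-(triethylsilyloxy)-5α-methyl-2α-isopropenylcyclohept-7-ene | CC(C)(C)[Si](C)(C)O[C@@H]1C[C@@H](C(C)=C)C=C[C@](O[Si](CC)(CC)CC)(C(=O)/C=C/C)[C@H]1C | intermediate
25 | 2α-(3-hydroxyprop-1-en-2-yl) analogue of 24 (C9 allylic alcohol) | CC(C)(C)[Si](C)(C)O[C@@H]1C[C@@H](C(=C)CO)C=C[C@](O[Si](CC)(CC)CC)(C(=O)/C=C/C)[C@H]1C | intermediate (not isolated)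
26 | 2α-(3-oxoprop-1-en-2-yl) analogue of 24 (C9 enal) | CC(C)(C)[Si](C)(C)O[C@@H]1C[C@@H](C(=C)C=O)C=C[C@](O[Si](CC)(CC)CC)(C(=O)/C=C/C)[C@H]1C | intermediate
27 | 2-substituted acrylic acid (C9 acid on the 2α side chain of 24) | CC(C)(C)[Si](C)(C)O[C@@H]1C[C@@H](C(=C)C(=O)O)C=C[C@](O[Si](CC)(CC)CC)(C(=O)/C=C/C)[C@H]1C | intermediate
28 | 7β,1β-epoxide of 27 | CC(C)(C)[Si](C)(C)O[C@@H]1C[C@@H](C(=C)C(=O)O)[C@@H]2O[C@@H]2[C@](O[Si](CC)(CC)CC)(C(=O)/C=C/C)[C@H]1C | intermediate (not isolated)
29 | cis-fused α-methylene-γ-lactone with 7β-OH, 6α-OTES, 6β-crotonoyl, 5α-Me, 4β-OTBS | C=C1C(=O)O[C@@H]2[C@H]1C[C@@H](O[Si](C)(C)C(C)(C)C)[C@H](C)[C@@](O[Si](CC)(CC)CC)(C(=O)/C=C/C)[C@H]2O | intermediate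
30 | isovaleryl chloride | CC(C)CC(=O)Cl | starting material
31 | 7β-isovalerate of 29 | C=C1C(=O)O[C@@H]2[C@H]1C[C@@H](O[Si](C)(C)C(C)(C)C)[C@H](C)[C@@](O[Si](CC)(CC)CC)(C(=O)/C=C/C)[C@H]2OC(=O)CC(C)C | intermediate
32 | CNP0186412.1 | C=C1C(=O)O[C@@H]2[C@H]1C[C@@H](O)[C@H](C)[C@@](O)(C(=O)/C=C/C)[C@H]2OC(=O)CC(C)C | target

**Count**

Total step count: 21. Longest linear sequence: 21 steps (1 to 32); 2, 10 and 30 are bought and enter in steps 1, 6 and 20.

**Steps most likely to fail**

1. Step 8 (Claisen ring expansion). What may go wrong: traces of acid may isomerise the exocyclic enol ether to the endocyclic one before it rearranges, or the shift may be slow because the vinyl ether has to twist out of the furan plane, so that thermal loss of the diene competes. Fallback: the same C2–C3/O–C7 reorganisation is run as a Lewis-acid-promoted process. Starting from 13, i-Bu3Al (CH2Cl2, −78 °C to rt) binds the ether oxygen, brings about the shift at low temperature and then reduces the aluminium-bound ketone by β-hydride transfer. This should give 3-(tert-butyldimethylsilyloxy)-2-methyl-6-(prop-1-en-2-yl)cyclohept-4-en-1-ol F1 as a mixture of C4 epimers, and Dess–Martin oxidation of F1 returns to the route at 14.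

2. Step 13 (acyl-anion addition to the C6 ketone). What may go wrong: poor facial selectivity, since the β-silyloxy group at C4 may offset the bias of the C5 methyl, or enolisation of the ketone by the basic organolithium. Fallback: starting from 18, HC≡CMgBr (THF, −78 to 0 °C) is used instead. This slim, less basic sp nucleophile follows the axial-type trajectory that a bulky sp2 reagent avoids, and is the reagent to use if the β face is reached better that way; it should give the propargylic alcohol 6β-ethynyl-4β-(tert-butyldimethylsilyloxy)-5α-methyl-2α-isopropenylcyclohept-7-en-6α-ol F2. Markovnikov hydration of the terminal alkyne (Ph3PAuNTf2 cat., aqueous dioxane, rt) then gives the methyl ketone, and the route is rejoined at 20.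

3. Step 19 (epoxidation–lactonisation). What may go wrong: attack of the peracid on the α face, for instance if the crotonoyl group sits axial over the β face, which leaves an epoxide that cannot lactonise. Fallback: the preference for the α face is then used through a halohydrin. Starting from 27, Me3SiCHN2 (PhMe/MeOH) gives the methyl ester F3. NBS in aqueous acetone should place bromine on the more accessible α face and water anti to it, giving the 7α-bromo-1β-hydroxy bromohydrin F4 (its regioisomer converges). K2CO3 in MeOH closes either regioisomer to the β-epoxy methyl ester F5, and Me3SnOH (1,2-dichloroethane, 80 °C) unmasks the acid, rejoining the route at 28, which lactonises to 29.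

**Further compounds**

F1 | step 8 | 3-(tert-butyldimethylsilyloxy)-2-methyl-6-(prop-1-en-2-yl)cyclohept-4-en-1-ol, C4 (route numbering) epimer mixture, other centres as in 14 | OC1C[C@@H](C(C)=C)C=C[C@@H](O[Si](C)(C)C(C)(C)C)[C@H]1C
F2 | step 13 | 6β-ethynyl-4β-(tert-butyldimethylsilyloxy)-5α-methyl-2α-isopropenylcyclohept-7-en-6α-ol | CC(C)(C)[Si](C)(C)O[C@@H]1C[C@@H](C(C)=C)C=C[C@](O)(C#C)[C@H]1C
F3 | step 19 | methyl ester of 27 | CC(C)(C)[Si](C)(C)O[C@@H]1C[C@@H](C(=C)C(=O)OC)C=C[C@](O[Si](CC)(CC)CC)(C(=O)/C=C/C)[C@H]1C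
F4 | step 19 | 7α-bromo-1β-hydroxy bromohydrin of F3 | CC(C)(C)[Si](C)(C)O[C@@H]1C[C@@H](C(=C)C(=O)OC)[C@H](O)[C@@H](Br)[C@](O[Si](CC)(CC)CC)(C(=O)/C=C/C)[C@H]1C
F5 | step 19 | 7β,1β-epoxide of F3 (methyl ester of 28) | CC(C)(C)[Si](C)(C)O[C@@H]1C[C@@H](C(=C)C(=O)OC)[C@@H]2O[C@@H]2[C@](O[Si](CC)(CC)CC)(C(=O)/C=C/C)[C@H]1C
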